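**Remarks on the chemistry (they hold for everything below)**

- Numbering and faces: five-membered ring C1(Me)–C2–C3–C4(O, iPr)–C5; seven-membered ring C5–C6–C7–C8–C9–C10–C1. β is the face of the C1 methyl group, α the opposite face. The target is 1β-Me, 4β-OH/4α-iPr, 5α-H, 6α-aroyloxy, 7-oxo, 8α-OH/8β-Me, 9α-OH.
- Correction of a name: the chain on the carbinol carbon of the key precursor is a 3-diazo-2-oxobutyl group (the compound is a 2-diazoheptan-3-one). "2-Diazo-3-oxopentyl" would count the carbinol carbon twice. The connectivity C4–CH2–C(=O)–C(=N2)–CH3 is the one used here.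
- Redesign of the precursor: a methoxymethyl ether on the C4 oxygen would sit where a five-membered oxonium ylide can form from the carbenoid, and an acetal carbon migrates readily from such an ylide. The C4 oxygen is therefore carried as a triethylsilyl ether, which is hindered, weakly basic and has no easily migrating group. It is still smaller than isopropyl at the ring.
- Use of the C9 oxygen: hydride would be expected to reach a C9 ketone from the α face (anti to the C1 and C8 methyl groups) and give the 9β-alcohol. The C9 methoxy group is therefore used only to place the C8=C9 double bond, and both C8–O and C9–O are made by one syn-dihydroxylation from the α face.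
- Chiral dirhodium arylsulfonylprolinates are made for donor/acceptor carbenoids. For an acceptor-only diazoketone the proven reagent control comes from monovalent copper bis(oxazoline) catalysts, which are kept as the fallback.
- Assumptions: the antipode of iPr-DuPHOS in step 3 is the one that directs allyl to the Si face of ketone 5; 4-(methoxymethoxy)benzoic acid (27) is bought.

## Structural features

The target is a daucane-type hydroazulene: a cyclopentane (C1–C5) fused across the C1–C5 bond to a cycloheptane (C5–C10 and C1), with a trans ring fusion (1β-methyl, 5α-hydrogen). C1 is a quaternary carbon with the angular methyl group and C4 is a tertiary carbinol with isopropyl, so the ring-fusion methine C5 lies between two fully substituted carbons. Six stereocentres are present: C4, C5 and C6 are contiguous, C8 and C9 are contiguous, and C1 is next to C5. The relative arrangement is 4β-OH (cis to the C1 methyl), 5α-H, 6α-aroyloxy, 8α-OH/8β-Me and 9α-OH, that is an 8,9-cis-diol on the face opposite the angular methyl. The fragile groups are the α-acyloxy ketone (C6 epimerisation, acyl migration), the C7/C8 α-ketol and the C9-hydroxy/C7-keto aldol pair (α-ketol shift, retro-aldol), the acid-sensitive tertiary C4 alcohol and the phenolic ester. The real difficulty is the stereocontrolled build-up of four neighbouring oxygenated carbons (C6–C9) on a seven-membered ring around the hindered C1/C5/C4 triad. The key step uses the fact that the cycloheptane is a benzene ring (C5–C10) plus the single carbon C1, and that C7, C8 and C9 carry O, C and O as a 3,5-dioxygenated 4-methylphenyl group does; its local symmetry makes the two ipso–ortho bonds equivalent.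

## Logic of the disconnections

29 ⇒ 28 ⇒ 26 + 27. The O–Si bond at C4, the two acetal C–O bonds at C8/C9 and the aryl O–CH2 bond are cut first, then the acyl C–O bond at C6. The ester is the most base-labile group, so it goes on last, onto the only free hydroxyl. This removes the aryl part and leaves the fully oxygenated bicycle. The forward acylation must not epimerise C6, and one mild acid step must free four hydroxyls without dehydrating C4.

26 ⇒ 25. The C6–O bond is cut. C6 is the only enolisable position of the C7 ketone because C8 is quaternary, so the oxygen can come from an enolate oxidation. C6 becomes CH2 and one stereocentre is removed. The forward step needs attack on the α face of the enolate.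

25 ⇒ 24 ⇒ 23. The acetal is opened to the free 8α,9α-diol, then H2 is removed across C5–C6 and across C2–C3. The α-hydroxyls can deliver hydrogen to the α face of C5=C6, and C2=C3 is the last trace of the C2 carbonyl. The C5 stereocentre is removed and an enone is regained. The forward step needs hydroxyl direction to win, so the β-oriented C4 oxygen must stay silylated.

23 ⇒ 22 ⇒ 21. The C2–H bond is exchanged for C2–OSO2CF3, then the C8–O and C9–O bonds are cut together. A syn-dihydroxylation anti to the angular methyl gives exactly the 8α,9α-cis-diol. Two stereocentres are removed and a cross-conjugated dienone results. The forward step needs site selectivity for C8=C9 over C5=C6 and over the enol triflate.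

21 ⇒ 19 ⇒ 18 ⇒ 17. The enone is transposed back (C7=O to C7–OMe, C9–H to C9=O), the C9 carbonyl is returned to its enol ether, and the C2 enol triflate is returned to the ketone. This maps 21 onto the direct ring-expansion product. The forward sequence needs hydrolysis of the terminal enol ether only, a 1,2-reduction, and enolisation at C3 without β-elimination of the C4 oxygen.

17 ⇒ 15. The bonds C1–C5 and C1–C10 are cut. Both rings open at once, the arene reappears and the C1 stereocentre is removed. The forward step needs carbenoid addition to the arene to beat hydride shift, C–H insertion and ylide formation, and it needs C4 to control C1.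

15 ⇒ 13 ⇒ 12 ⇒ 10 + 11. The C1=N2 bond is cut, the C2 ketone is taken back to the carbinol and the C1–C2 bond is cut. An ethyl ketone is the stable carrier of the diazo group and comes from an aldehyde and a two-carbon Grignard reagent. The forward diazo transfer needs enolisation on the ethyl side and not at C3.

10 ⇒ 8 ⇒ 7 ⇒ 5 + 6. The aldehyde is traced to a terminal alkene, the O–Si bond is cut, then the C3–C4 bond. A tertiary homoallylic alcohol comes from a ketone and an allyl nucleophile; this is the only stereocentre made by a reagent, and all others follow from it. The forward step needs face discrimination between aryl and isopropyl.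

5 ⇒ 3 + 4 and 3 ⇒ 1. The C4–CH(CH3)2 bond and the amide C–N bond are cut. This ends at commercial 1 and 4. The forward step needs single addition of a hindered Grignard reagent.

## Other disconnections considered

Alternative 1: The cut is C5–C6, read backwards as a ring contraction. C6 becomes a formyl group on C7 of a trans-hydrindane, the tertiary α-hydroxy aldehyde A2. Forward, Al(OiPr)3 chelates hydroxyl and formyl oxygen and C5 migrates from C7 to the formyl carbon (α-ketol shift) to give A1. In its favour: A1 is the same compound as 26 of the chosen route, so it meets the chosen plan two steps before the target. The shift is suprafacial with retention at C5, so the trans fusion is carried over from a six-membered ring where it is easy to set; on this point the alternative is better than a late hydrogenation. It also delivers C6–OH next to C7=O directly, and it needs no diazo compound and no oxygen that is later removed (C2, C9); on these points it is equal or better. Against it: A2 must already hold six stereocentres, among them the fully substituted C7 and C8. Either C5 or C8 could migrate, and α-ketol shifts are reversible. The key step enlarges one ring and forms one bond, where the chosen step forms two rings and two bonds from an acyclic chain. Reaching A2 should take clearly more steps than the seventeen that lead to 26.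

Alternative 2: The cut is C4–C5. Forward, Rh2(OAc)4 turns the α-diazo ester A4 into a carbenoid at C5 that inserts with retention into the C4–H bond to give cyclopentane A3. In its favour: C4 starts as a secondary carbinol, which is easier to make in high enantiopurity than a tertiary one from a hindered ketone; here the alternative is better. The C–H bond next to oxygen is activated, and C1, C4 and C5 are set on one ring in one step. There is no redundant oxygen. Against it: only one ring and one bond are formed. The whole cycloheptane with its four oxygenated carbons must still be grown from the ester and vinyl groups. The quaternary C1 must be made in an open chain, and the carbenoid can also attack the acetal CH2, the isopropyl methine or the vinyl group. Mechanistically both plans rest on rhodium carbenoids with comparable chemoselectivity questions (equal). In structure and step economy the chosen plan is more convergent.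

Alternative 3: The cut is C6–C7. Forward, the (Z)-enoyl selenide A6 gives an acyl radical with (Me3Si)3SiH; it closes 7-endo on the exocyclic methylene and the C5 radical takes hydrogen to give A5. In its favour: A5 already has C7=O and C8=C9, the enone that the chosen route reaches only after triflation, hydrolysis and transposition. It is ready for the same α-face dihydroxylation, and nothing has to be removed at C2 or C9; in functional-group economy on the seven-membered ring it is better. The 7-endo mode is favoured because the 6-exo mode would form a quaternary centre, and enoyl radicals do not lose CO. Against it: the cyclopentane with two fully substituted carbons beside the methylene must be made first, stereoselectively. C5 is set by hydrogen-atom transfer to a tertiary radical between two quaternary carbons, with no directing group; the chosen plan uses hydroxyl direction there and is better on this point. C6 still needs its oxygen, and selenium and silane are used in stoichiometric amount. One ring per key step against two; the overall length is likely to be similar and not shorter.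

Key step: step 9

## Route

Step 1
Reactants: 1 3,5-dimethoxy-4-methylbenzoic acid
Product: 3 N,3,5-trimethoxy-N,4-dimethylbenzamide, via acyl imidazolide 2 (not isolated)
Conditions: CDI, CH2Cl2, 23 °C; then MeNHOMe·HCl, 23 °C
Reagents that add atoms: N,O-dimethylhydroxylamine hydrochloride, CNOC.Cl; 1,1'-carbonyldiimidazole, O=C(n1ccnc1)n1ccnc1 (its imidazolyl group is present only in 2)
Why: Acyl substitution through the acyl imidazolide (Weinreb amide formation); the by-products are only imidazole and CO2 and no sensitive group is present.

Step 2
Reactants: 3 N,3,5-trimethoxy-N,4-dimethylbenzamide; 4 isopropylmagnesium chloride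
Product: 5 1-(3,5-dimethoxy-4-methylphenyl)-2-methylpropan-1-one
Conditions: iPrMgCl, THF, 0 → 23 °C; aq. NH4Cl
Reagents that add atoms: none
Why: Weinreb ketone synthesis; the magnesium chelate of the tetrahedral adduct holds until work-up, so the Grignard reagent should add once only.

Step 3
Reactants: 5 1-(3,5-dimethoxy-4-methylphenyl)-2-methylpropan-1-one; 6 allylboronic acid pinacol ester
Product: 7 (3R)-3-(3,5-dimethoxy-4-methylphenyl)-2-methylhex-5-en-3-ol
Conditions: CuF(PPh3)3·2EtOH (3 mol %), iPr-DuPHOS (6 mol %, antipode for Si-face attack), La(OiPr)3 (4.5 mol %), DMF, −40 °C; aq. work-up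
Reagents that add atoms: none
Why: Catalytic asymmetric allylboration of a ketone through a chiral allylcopper species that is regenerated by boron-to-copper transmetalation; addition to the Si face (aryl as large, isopropyl as small group) gives the R carbinol, which becomes C4 and is the source of all later stereocontrol.

Step 4
Reactants: 7 (3R)-3-(3,5-dimethoxy-4-methylphenyl)-2-methylhex-5-en-3-ol
Product: 8 triethyl{[(3R)-3-(3,5-dimethoxy-4-methylphenyl)-2-methylhex-5-en-3-yl]oxy}silane
Conditions: Et3SiOTf, 2,6-lutidine, CH2Cl2, −78 → 0 °C
Reagents that add atoms: triethylsilyl trifluoromethanesulfonate, CC[Si](CC)(CC)OS(=O)(=O)C(F)(F)F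
Why: Silylation of a hindered tertiary alcohol with a silyl triflate; the meta methoxy groups do not stabilise a benzylic cation, so ionisation should not compete, and the ether blocks retro-aldol and O–H insertion later.

Step 5
Reactants: 8 triethyl{[(3R)-3-(3,5-dimethoxy-4-methylphenyl)-2-methylhex-5-en-3-yl]oxy}silane
Product: 10 (3R)-3-(3,5-dimethoxy-4-methylphenyl)-4-methyl-3-(triethylsilyloxy)pentanal, via terminal 1,2-diol 9 (not isolated)
Conditions: K2OsO4·2H2O (2 mol %), NaIO4, 2,6-lutidine, dioxane/H2O (3:1), 23 °C
Reagents that add atoms: sodium periodate (terminal oxidant; source of the new oxygen through the osmium oxo species), [Na+].[O-][I](=O)(=O)=O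
Why: Lemieux–Johnson cleavage (osmium-catalysed dihydroxylation, then periodate glycol cleavage); it is chosen over ozonolysis because the electron-rich arene is not attacked and no ozonide is handled.

Step 6
Reactants: 10 (3R)-3-(3,5-dimethoxy-4-methylphenyl)-4-methyl-3-(triethylsilyloxy)pentanal; 11 ethylmagnesium bromide
Product: 12 (5R)-5-(3,5-dimethoxy-4-methylphenyl)-6-methyl-5-(triethylsilyloxy)heptan-3-ol (both C3 epimers)
Conditions: EtMgBr, THF, −78 → 0 °C; aq. NH4Cl
Reagents that add atoms: none
Why: Grignard addition to an aldehyde; the new carbinol centre is oxidised in the next step, so its configuration is irrelevant.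

Step 7
Reactants: 12 (5R)-5-(3,5-dimethoxy-4-methylphenyl)-6-methyl-5-(triethylsilyloxy)heptan-3-ol
Product: 13 (5R)-5-(3,5-dimethoxy-4-methylphenyl)-6-methyl-5-(triethylsilyloxy)heptan-3-one
Conditions: Dess–Martin periodinane, NaHCO3, CH2Cl2, 23 °C
Reagents that add atoms: none
Why: Dess–Martin oxidation under buffered, near-neutral conditions, which spares the β-silyloxy ketone from elimination.

Step 8
Reactants: 13 (5R)-5-(3,5-dimethoxy-4-methylphenyl)-6-methyl-5-(triethylsilyloxy)heptan-3-one
Product: 15 (5R)-2-diazo-5-(3,5-dimethoxy-4-methylphenyl)-6-methyl-5-(triethylsilyloxy)heptan-3-one, via trifluoroacetyl diketone 14 (not isolated)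
Conditions: LiN(SiMe3)2, THF, −78 °C; CF3CO2CH2CF3, −78 °C; 5% aq. HCl work-up; then 4-acetamidobenzenesulfonyl azide, Et3N, H2O (1 equiv), MeCN, 23 °C
Reagents that add atoms: 4-acetamidobenzenesulfonyl azide, CC(=O)Nc1ccc(cc1)S(=O)(=O)N=[N+]=[N-]; 2,2,2-trifluoroethyl trifluoroacetate, FC(F)(F)COC(=O)C(F)(F)F (its trifluoroacetyl group is present only in 14)
Why: Detrifluoroacetylative diazo transfer (Danheiser); the kinetic enolate should form at the open ethyl CH2 and not at the neopentyl-type C3 methylene, and the activated 1,3-diketone takes N2 from the sulfonyl azide with loss of the trifluoroacetyl group. The crystalline acetamido azide is the safer transfer reagent and 15 is used as a solution.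

Step 9
Reactants: 15 (5R)-2-diazo-5-(3,5-dimethoxy-4-methylphenyl)-6-methyl-5-(triethylsilyloxy)heptan-3-one
Product: 17 hydroazulene trienone (C2=O; C5=C6, C7=C8, C9=C10; OMe at C7 and C9, Me at C8; 1β-Me, 4β-OSiEt3, 4α-iPr), via norcaradiene 16 (not isolated)
Conditions: Rh2(O2CCMe3)4 (1 mol %), CH2Cl2, slow addition of 15, 23 → 40 °C; filtration through basic Al2O3
Reagents that add atoms: none
Why: The dirhodium tetracarboxylate extrudes N2 from 15 to give an electrophilic carbenoid at C1, which adds across the ipso–ortho π bond of the arene (bonds C1–C5 and C1–C10) to give norcaradiene 16; disrotatory 6π electrocyclic opening of the C5–C10 bond then gives cycloheptatriene 17 (intramolecular Büchner reaction of an aryl-tethered α-diazoketone, known for 2-diazo-5-arylpentan-3-ones). The cyclopentanone closes by attack of the tethered carbenoid on the ipso carbon through a five-membered, bicyclo[3.1.0]-like transition state (5-exo with respect to the arene π bond), and the seven-membered ring arises by one-carbon expansion of the benzene ring, so no medium-ring closure is needed. The only new stereocentre, C1, is controlled by C4: in the envelope transition state the bulkier isopropyl group should take the pseudo-equatorial position on the side of the ortho carbon under attack and the slimmer silyloxy oxygen the side of the spectator ortho C–H, which places the C1 methyl cis to the C4 oxygen; benzylic-substituted diazoketones of this class are known to put the benzylic substituent trans to the angular methyl. The two ortho carbons are constitutionally equivalent because the arene is symmetric about the C4–C5 axis, so one regioisomer is possible and the methoxy groups end at C7 and C9. Selectivity over 1,2-hydride shift from the C1 methyl, over insertion into the isopropyl methine C–H and over oxonium ylide formation should come from the bulky carboxylate and slow addition, from the deactivation of a C–H bond β to oxygen, and from the hindered, weakly basic silyl ether. Acid is excluded during work-up because the donor-substituted cycloheptatriene can re-aromatise to a 2-tetralone.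

Step 10
Reactants: 17 hydroazulene trienone
Product: 18 C2 enol triflate (C2(OSO2CF3)=C3; C5=C6, C7=C8, C9=C10; OMe at C7 and C9; 1β-Me, 4β-OSiEt3)
Conditions: LiN(SiMe3)2, THF, −78 °C; then N-(5-chloropyridin-2-yl)bis(trifluoromethanesulfonimide), −78 → −40 °C
Reagents that add atoms: N-(5-chloropyridin-2-yl)bis(trifluoromethanesulfonimide), FC(F)(F)S(=O)(=O)N(c1ccc(Cl)cn1)S(=O)(=O)C(F)(F)F
Why: Enol triflate formation with the Comins reagent; the C2 ketone can enolise only towards C3 (C1 is quaternary), and trapping the lithium enolate cold should outrun β-elimination of the C4 silyloxy group. The triflate prepares a non-radical removal of the C2 oxygen and takes away the carbonyl that acid-promoted re-aromatisation would need.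

Step 11
Reactants: 18 C2 enol triflate
Product: 19 vinylogous ester (C9=O; C8=C7(OMe); C6=C5; C2(OSO2CF3)=C3)
Conditions: (CO2H)2, THF/H2O (4:1), 0 °C
Reagents that add atoms: water, O
Why: Enol ether hydrolysis; protonation at C10, the terminus of the trienyl diether, gives a cation stabilised by both methoxy groups, water adds at C9 and methanol is lost. The remaining C7 methoxy group is then part of a vinylogous ester and resists further hydrolysis, and the linear C9=O/C8=C7/C6=C5 conjugation makes 19 also the thermodynamic isomer.

Step 12
Reactants: 19 vinylogous ester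
Product: 21 cross-conjugated dienone (C7=O; C5=C6, C8=C9; C2(OSO2CF3)=C3), via allylic alcohol 20 (not isolated)
Conditions: iBu2AlH, CH2Cl2, −78 °C; then 1 M HCl, THF, 0 → 23 °C
Reagents that add atoms: water, O (supplies the C7 carbonyl oxygen)
Why: Stork–Danheiser transposition; 1,2-reduction of the vinylogous ester carbonyl gives 20, which in aqueous acid loses the C9 hydroxyl and the methyl group of the enol ether and ends as the enone with C7=O and C8=C9. The enol triflate should be inert to the aluminium hydride at −78 °C.

Step 13
Reactants: 21 cross-conjugated dienone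
Product: 22 8α,9α-diol (C7=O; C5=C6; C2(OSO2CF3)=C3)
Conditions: OsO4 (5 mol %), NMO, citric acid, t-BuOH/H2O (1:1), 23 °C; aq. Na2SO3
Reagents that add atoms: osmium tetroxide, O=[Os](=O)(=O)=O, with N-methylmorpholine N-oxide as terminal oxidant, C[N+]1([O-])CCOCC1
Why: Upjohn syn-dihydroxylation; C5=C6 is shielded by two fully substituted neighbours and the enol triflate is electron-poor, so C8=C9 should react. Approach anti to the pseudo-axial C1 methyl sets C8 and C9 together as the 8α,9α-cis-diol with the C8 methyl β.

Step 14
Reactants: 22 8α,9α-diol
Product: 23 dienone diol (C2=C3; C5=C6; C7=O; 8α,9α-diol)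
Conditions: Pd(OAc)2 (5 mol %), PPh3 (10 mol %), HCO2H, n-Bu3N, DMF, 50 °C
Reagents that add atoms: none
Why: Palladium-catalysed formate reduction of an enol triflate (oxidative addition, decarboxylation of formate to a palladium hydride, reductive elimination); the C2 oxygen is replaced by hydrogen without a radical or cation at C2, which next to the vinyl-bearing C1 could rearrange.

Step 15
Reactants: 23 dienone diol
Product: 24 saturated 7-ketone (5α-H; 8α,9α-diol; 4β-OSiEt3)
Conditions: H2 (1 atm), [Ir(cod)(PCy3)(py)]PF6 (10 mol %), CH2Cl2, 0 → 23 °C
Reagents that add atoms: none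
Why: Hydroxyl-directed homogeneous hydrogenation (Crabtree catalyst); the 8α- and 9α-hydroxyls bind iridium and should deliver H2 to the α face of C5=C6, which sets 5α-H and the trans ring fusion, while the silylated β oxygen at C4 cannot direct. The disubstituted C2=C3 bond is saturated in the same operation, which completes the removal of the C2 carbonyl.

Step 16
Reactants: 24 saturated 7-ketone
Product: 25 8α,9α-acetonide of 24
Conditions: Me2C(OMe)2, PPTS (cat.), CH2Cl2, 23 °C
Reagents that add atoms: 2,2-dimethoxypropane, COC(C)(C)OC
Why: Acetonide formation on a cis-1,2-diol by transketalisation; it masks both hydroxyls for the enolate step and leaves C6 as the only site for later acylation.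

Step 17
Reactants: 25 8α,9α-acetonide of 24
Product: 26 6α-hydroxy ketone (6α-OH, 5α-H, C7=O, 8α,9α-acetonide, 4β-OSiEt3)
Conditions: KN(SiMe3)2, THF, −78 °C; then 2-(phenylsulfonyl)-3-phenyloxaziridine, −78 °C; aq. NH4Cl
Reagents that add atoms: 2-(phenylsulfonyl)-3-phenyloxaziridine, O=S(=O)(c1ccccc1)N1OC1c1ccccc1
Why: Davis oxidation of the potassium enolate; the ketone can enolise only towards C6, and the β face of C6 is screened by the two 1,3-related β-methyl groups on C1 and C8, so the oxidant should enter from the α face. The 6α-hydroxyl (equatorial, cis to neither methyl) is also the epimer expected at equilibrium.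

Step 18
Reactants: 26 6α-hydroxy ketone; 27 4-(methoxymethoxy)benzoic acid
Product: 28 6α-[4-(methoxymethoxy)benzoyl] ester of 26
Conditions: EDC·HCl, DMAP, CH2Cl2, 0 → 23 °C
Reagents that add atoms: none
Why: Steglich esterification; the C6 hydroxyl is the only free one, and the mild carbodiimide conditions should leave the α-acyloxy ketone unepimerised.

Step 19
Reactants: 28 6α-[4-(methoxymethoxy)benzoyl] ester of 26
Product: 29 CNP0241001.1
Conditions: 2 M HCl, THF/H2O, 23 → 35 °C
Reagents that add atoms: none
Why: Acid hydrolysis removes the silyl ether, the acetonide and the aryl methoxymethyl acetal in one operation; dilute acid near room temperature is chosen so that the tertiary C4 alcohol does not dehydrate and the ester does not migrate.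

## Compound list

1 | 3,5-dimethoxy-4-methylbenzoic acid | COc1cc(cc(OC)c1C)C(O)=O | starting material
2 | 1-(3,5-dimethoxy-4-methylbenzoyl)imidazole | COc1cc(cc(OC)c1C)C(=O)n1ccnc1 | intermediate
3 | N,3,5-trimethoxy-N,4-dimethylbenzamide | COc1cc(cc(OC)c1C)C(=O)N(C)OC | intermediate
4 | isopropylmagnesium chloride | CC(C)[Mg]Cl | starting material
5 | 1-(3,5-dimethoxy-4-methylphenyl)-2-methylpropan-1-one | COc1cc(cc(OC)c1C)C(=O)C(C)C | intermediate
6 | allylboronic acid pinacol ester | C=CCB1OC(C)(C)C(C)(C)O1 | starting material
7 | (3R)-3-(3,5-dimethoxy-4-methylphenyl)-2-methylhex-5-en-3-ol | CC(C)[C@](O)(CC=C)c1cc(OC)c(C)c(OC)c1 | intermediate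
8 | triethyl{[(3R)-3-(3,5-dimethoxy-4-methylphenyl)-2-methylhex-5-en-3-yl]oxy}silane | CC(C)[C@](O[Si](CC)(CC)CC)(CC=C)c1cc(OC)c(C)c(OC)c1 | intermediate
9 | (4R)-4-(3,5-dimethoxy-4-methylphenyl)-5-methyl-4-(triethylsilyloxy)hexane-1,2-diol (both C2 epimers) | CC(C)[C@](O[Si](CC)(CC)CC)(CC(O)CO)c1cc(OC)c(C)c(OC)c1 | intermediate
10 | (3R)-3-(3,5-dimethoxy-4-methylphenyl)-4-methyl-3-(triethylsilyloxy)pentanal | CC(C)[C@](O[Si](CC)(CC)CC)(CC=O)c1cc(OC)c(C)c(OC)c1 | intermediate
11 | ethylmagnesium bromide | CC[Mg]Br | starting material
12 | (5R)-5-(3,5-dimethoxy-4-methylphenyl)-6-methyl-5-(triethylsilyloxy)heptan-3-ol (both C3 epimers) | CC(C)[C@](O[Si](CC)(CC)CC)(CC(O)CC)c1cc(OC)c(C)c(OC)c1 | intermediate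
13 | (5R)-5-(3,5-dimethoxy-4-methylphenyl)-6-methyl-5-(triethylsilyloxy)heptan-3-one | CC(C)[C@](O[Si](CC)(CC)CC)(CC(=O)CC)c1cc(OC)c(C)c(OC)c1 | intermediate
14 | (6R)-6-(3,5-dimethoxy-4-methylphenyl)-1,1,1-trifluoro-3,7-dimethyl-6-(triethylsilyloxy)octane-2,4-dione (C3 epimers) | CC(C)[C@](O[Si](CC)(CC)CC)(CC(=O)C(C)C(=O)C(F)(F)F)c1cc(OC)c(C)c(OC)c1 | intermediate
15 | (5R)-2-diazo-5-(3,5-dimethoxy-4-methylphenyl)-6-methyl-5-(triethylsilyloxy)heptan-3-one | CC(C)[C@](O[Si](CC)(CC)CC)(CC(=O)C(C)=[N+]=[N-])c1cc(OC)c(C)c(OC)c1 | intermediate
16 | norcaradiene valence tautomer of 17 (cyclopropane C1–C5–C10; C6=C7 and C8=C9; C2=O) | CC(C)[C@]1(O[Si](CC)(CC)CC)CC(=O)[C@]2(C)[C@H]3C(OC)=C(C)C(OC)=C[C@@]123 | intermediate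
17 | hydroazulene trienone: C2=O; C5=C6, C7=C8, C9=C10; 7,9-dimethoxy; 8-methyl; 1β-methyl; 4β-triethylsilyloxy; 4α-isopropyl | CC(C)[C@]1(O[Si](CC)(CC)CC)CC(=O)[C@]2(C)C=C(OC)C(C)=C(OC)C=C21 | intermediate
18 | C2 enol triflate of 17: C2(OSO2CF3)=C3; C5=C6, C7=C8, C9=C10 | CC(C)[C@]1(O[Si](CC)(CC)CC)C=C(OS(=O)(=O)C(F)(F)F)[C@]2(C)C=C(OC)C(C)=C(OC)C=C21 | intermediate
19 | vinylogous ester: C9=O; C8=C7(OMe); C6=C5; C2(OSO2CF3)=C3; 1β-methyl; 4β-triethylsilyloxy | CC(C)[C@]1(O[Si](CC)(CC)CC)C=C(OS(=O)(=O)C(F)(F)F)[C@]2(C)CC(=O)C(C)=C(OC)C=C21 | intermediate
20 | C9 allylic alcohol from 19 (both C9 epimers) | CC(C)[C@]1(O[Si](CC)(CC)CC)C=C(OS(=O)(=O)C(F)(F)F)[C@]2(C)CC(O)C(C)=C(OC)C=C21 | intermediate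
21 | cross-conjugated dienone: C7=O; C5=C6; C8=C9; C2(OSO2CF3)=C3 | CC(C)[C@]1(O[Si](CC)(CC)CC)C=C(OS(=O)(=O)C(F)(F)F)[C@]2(C)CC=C(C)C(=O)C=C21 | intermediate
22 | 8α,9α-diol (8β-methyl) of 21: C7=O; C5=C6; C2(OSO2CF3)=C3 | CC(C)[C@]1(O[Si](CC)(CC)CC)C=C(OS(=O)(=O)C(F)(F)F)[C@]2(C)C[C@H](O)[C@](C)(O)C(=O)C=C21 | intermediate
23 | dienone diol: C2=C3; C5=C6; C7=O; 8α,9α-diol | CC(C)[C@]1(O[Si](CC)(CC)CC)C=C[C@]2(C)C[C@H](O)[C@](C)(O)C(=O)C=C21 | intermediate
24 | saturated 7-ketone: 5α-H; 8α,9α-diol; 1β-methyl; 4β-triethylsilyloxy | CC(C)[C@]1(O[Si](CC)(CC)CC)CC[C@]2(C)C[C@H](O)[C@](C)(O)C(=O)C[C@H]21 | intermediate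
25 | 8α,9α-O-isopropylidene derivative of 24 | CC(C)[C@]1(O[Si](CC)(CC)CC)CC[C@]2(C)C[C@@H]3OC(C)(C)O[C@]3(C)C(=O)C[C@H]21 | intermediate
26 | 6α-hydroxy derivative of 25 | CC(C)[C@]1(O[Si](CC)(CC)CC)CC[C@]2(C)C[C@@H]3OC(C)(C)O[C@]3(C)C(=O)[C@H](O)[C@H]21 | intermediate
27 | 4-(methoxymethoxy)benzoic acid | COCOc1ccc(cc1)C(O)=O | starting material
28 | 6α-[4-(methoxymethoxy)benzoyl] ester of 26 | CC(C)[C@]1(O[Si](CC)(CC)CC)CC[C@]2(C)C[C@@H]3OC(C)(C)O[C@]3(C)C(=O)[C@H](OC(=O)c4ccc(OCOC)cc4)[C@H]21 | intermediate
29 | CNP0241001.1: 4β,8α,9α-trihydroxy-6α-(4-hydroxybenzoyloxy)-1β,8β-dimethyl-4α-isopropyl-5α-H hydroazulen-7-one (numbering of the remarks) | CC(C)[C@]1(O)CC[C@]2(C)C[C@H](O)[C@](C)(O)C(=O)[C@H](OC(=O)c3ccc(O)cc3)[C@H]21 | target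

## Step count and least certain steps

Total step count: 19. Longest linear sequence: 19 steps (1 → 29); 4, 6, 11 and 27 are bought.

Step 9 (key step). The carbenoid may be diverted before or after it reaches the arene: 1,2-hydride shift from the C1 methyl, or re-aromatising ring opening of the norcaradiene/cycloheptatriene, which the two methoxy donors favour. The preference for the C1 methyl cis to the C4 oxygen may also be weaker than the size difference suggests. Fallback: reagent control in place of substrate control, with a copper carbenoid in place of the rhodium carbenoid. From 15 the cyclisation is run with Cu(MeCN)4PF6, a C2-symmetric bis(oxazoline) ligand of the antipode matched to C4, and Na[B(3,5-(CF3)2C6H3)4] in CH2Cl2. This catalyst class is known to decide which ipso–ortho bond of aryl-tethered α-diazoketones is attacked. The path returns at 17 and makes no new compound (F0).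

Step 3. Allyl transfer to a ketone whose two substituents are both large may be slow, and face discrimination between aryl and isopropyl may be poor. Fallback from 5, returning at 7: the stereocentre is first set by reduction and then made tertiary by lithiation–borylation. CBS reduction of 5 (2-methyl-CBS-oxazaborolidine, antipode chosen for the R alcohol; BH3·SMe2) should give (1R)-1-(3,5-dimethoxy-4-methylphenyl)-2-methylpropan-1-ol F1. Carbamoylation (iPr2NCOCl, Et3N) gives the N,N-diisopropylcarbamate F2. Lithiation with s-BuLi/TMEDA in Et2O at −78 °C (retention), borylation with 6 (retention) and 1,2-migration of allyl with inversion (MgBr2·OEt2/MeOH) give the tertiary boronic ester F3. Oxidation with NaOH/H2O2 (retention) gives 7.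

Step 11. Water may add at C7 instead of C9, or hydrolysis may run on to the 7,9-dione, so that the vinylogous ester is not obtained as one isomer. Fallback from 18, returning at 21: exhaustive hydrolysis (1 M HCl, THF) gives the 7,9-dione F4. The non-conjugated C9 ketone is reduced in preference to the cross-conjugated C7 ketone (NaBH4, EtOH/CH2Cl2, −78 °C) to the 9-hydroxy-7-ketone F5. Mesylation (MsCl, Et3N) gives the mesylate F6, which eliminates with DBU to the C8=C9 enone 21.

Step 15. Hydrogenation of the hindered, electron-poor C5=C6 bond may stall through chelation of the cationic iridium by the diol, or hydroxyl direction may not override the steric bias. Fallback from 23, returning at 25: conjugate hydride addition in place of hydrogenation. The diol is first protected (Me2C(OMe)2, PPTS) as the acetonide F7. Copper hydride 1,4-reduction ([(Ph3P)CuH]6 cat., PhMe2SiH, toluene) gives the dimethylphenylsilyl enol ether F8, which is hydrolysed on work-up to the Δ2-ketone F9. Hydrogenation of the remaining C2=C3 bond over 10% Pd/C gives 25. In this variant the face at C5 is decided by steric approach alone.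

Step 17. The oxaziridine may attack the β face of the enolate, or the enolate may add to the sulfonimine by-product. Fallback from 25, returning at 28: if the oxidation gives the 6β-alcohol F10 (6-epi-26), it is esterified with inversion under Mitsunobu conditions (27, PPh3, diisopropyl azodicarboxylate, THF), which gives 28 directly and skips step 18.

## Further compounds

F0 | step 9 | none | none
F1 | step 3 | (1R)-1-(3,5-dimethoxy-4-methylphenyl)-2-methylpropan-1-ol | CC(C)[C@@H](O)c1cc(OC)c(C)c(OC)c1
F2 | step 3 | (1R)-1-(3,5-dimethoxy-4-methylphenyl)-2-methylpropyl N,N-diisopropylcarbamate | CC(C)[C@@H](OC(=O)N(C(C)C)C(C)C)c1cc(OC)c(C)c(OC)c1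
F3 | step 3 | 2-[3-(3,5-dimethoxy-4-methylphenyl)-2-methylhex-5-en-3-yl]-4,4,5,5-tetramethyl-1,3,2-dioxaborolane (boron in the position later taken by the hydroxyl) | C=CC[C@](c1cc(OC)c(C)c(OC)c1)(C(C)C)B1OC(C)(C)C(C)(C)O1
F4 | step 11 | 7,9-dione with C5=C6 and C2(OSO2CF3)=C3 (C8 epimers and enol forms) | CC(C)[C@]1(O[Si](CC)(CC)CC)C=C(OS(=O)(=O)C(F)(F)F)[C@]2(C)CC(=O)C(C)C(=O)C=C21
F5 | step 11 | 9-hydroxy-7-ketone with C5=C6 and C2(OSO2CF3)=C3 (C8 and C9 epimers) | CC(C)[C@]1(O[Si](CC)(CC)CC)C=C(OS(=O)(=O)C(F)(F)F)[C@]2(C)CC(O)C(C)C(=O)C=C21
F6 | step 11 | 9-methanesulfonate of F5 | CC(C)[C@]1(O[Si](CC)(CC)CC)C=C(OS(=O)(=O)C(F)(F)F)[C@]2(C)CC(OS(C)(=O)=O)C(C)C(=O)C=C21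
F7 | step 15 | 8α,9α-acetonide of 23 | CC(C)[C@]1(O[Si](CC)(CC)CC)C=C[C@]2(C)C[C@@H]3OC(C)(C)O[C@]3(C)C(=O)C=C21
F8 | step 15 | C6=C7 dimethylphenylsilyl enol ether (5α-H, C2=C3, 8α,9α-acetonide) | CC(C)[C@]1(O[Si](CC)(CC)CC)C=C[C@]2(C)C[C@@H]3OC(C)(C)O[C@]3(C)C(O[Si](C)(C)c4ccccc4)=C[C@H]21
F9 | step 15 | Δ2-7-ketone (5α-H, C2=C3, 8α,9α-acetonide) | CC(C)[C@]1(O[Si](CC)(CC)CC)C=C[C@]2(C)C[C@@H]3OC(C)(C)O[C@]3(C)C(=O)C[C@H]21
F10 | step 17 | 6β-hydroxy epimer of 26 | CC(C)[C@]1(O[Si](CC)(CC)CC)CC[C@]2(C)C[C@@H]3OC(C)(C)O[C@]3(C)C(=O)[C@@H](O)[C@H]21
A1 | alternative 1 | hydroazulene 6α-hydroxy-7-ketone with 8α,9α-acetonide and 4β-triethylsilyloxy (identical with 26) | CC(C)[C@]1(O[Si](CC)(CC)CC)CC[C@]2(C)C[C@@H]3OC(C)(C)O[C@]3(C)C(=O)[C@H](O)[C@H]21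
A2 | alternative 1 | trans-hydrindane tertiary α-hydroxy aldehyde (formyl and hydroxyl on C7; C7 configuration as the chelate model requires) | CC(C)[C@]1(O[Si](CC)(CC)CC)CC[C@]2(C)C[C@@H]3OC(C)(C)O[C@]3(C)[C@@](O)(C=O)[C@H]21
A3 | alternative 2 | cyclopentane with C4 tertiary MOM ether, C5 methyl ester, C1 methyl and vinyl | CC(C)[C@]1(OCOC)CC[C@](C)(C=C)[C@H]1C(=O)OC
A4 | alternative 2 | open-chain α-diazo ester with secondary MOM ether at C4 and quaternary C1 | CC(C)[C@H](OCOC)CC[C@](C)(C=C)C(=[N+]=[N-])C(=O)OC
A5 | alternative 3 | trans-fused bicyclic 2-methylcyclohept-2-enone (C7=O, C8=C9, 5α-H, 4β-OMOM) | CC(C)[C@]1(OCOC)CC[C@]2(C)CC=C(C)C(=O)C[C@H]21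
A6 | alternative 3 | (Z)-enoyl phenyl selenide on a 5-methylenecyclopentane (4β-OMOM, 1β-methyl) | CC(C)[C@]1(OCOC)CC[C@](C)(C/C=C(/C)C(=O)[Se]c2ccccc2)C1=C
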